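**Structural features**

The target 24 is a cyclopenta[c]pyran: a pyran ring (C1, O2, C3, C4, C4a, C7a) fused along C4a–C7a to a five-membered carbocycle (C5, C6, C7), together a planar 10π "pseudoazulene". C7, the carbon of the small ring next to fusion carbon C7a, carries a formyl group, and C4 carries the chain CH2–CH(OAc)–CH=C(CH3)–CH2CH2–CH=C(CH3)2. The only stereocentre is the acetoxy carbon C2′ (S); it lies between the ring-bound methylene C1′ and an (E)-trisubstituted olefin and has no stereogenic neighbour, so it must be set by a reagent. Fragile elements are the secondary allylic acetate (ionisation, elimination, cleavage by hydride or base), the electron-rich dienol-ether core (acid, electrophiles, oxidants), the aldehyde, and the two trisubstituted chain alkenes, which rule out catalytic hydrogenation and strong acid. The real difficulty is to place two different substituents at C4 and C7 of a bicycle with no dependable substitution chemistry while carrying an acid-labile allylic C–O bond. The feature exploited is the 1,2-relationship of the formyl carbon and C7a: reinserting that carbon between C7 and C7a turns the five-membered ring into the benzenoid ring of a 1H-isochromene with oxygen on C8 and nitrogen on C7, and a Wolff ring contraction regenerates exactly the C7 pattern.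

**Logic of the disconnections**

24 ⇒ 23 ⇒ 22. The acyl C–O bond of the acetate is cut and the free hydroxyl is then exchanged for a silyl ether. An acetate would not survive the hydride reduction needed at C7, whereas a silyl ether can be carried from the start. The forward steps must desilylate and acylate without ionising the allylic C–O bond or touching the aldehyde.

22 ⇒ 21 ⇒ 20. No skeletal bond is cut; the C7 substituent is taken from formyl through hydroxymethyl to methoxycarbonyl, because a ring contraction delivers a carboxyl carbon. The demand is a clean ester reduction and an immediate, acid-free re-oxidation, since 21 is an electron-rich heteroarylmethanol.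

20 ⇒ 19. Two hydrogens are added, at C1 and C7. A six-membered precursor of the contraction is a neutral closed-shell compound only if C1 is sp3, so the aromatic bicycle is traced to its 1,7-dihydro form. The forward oxidant must pick the C1–H/C7–H pair over the allylic positions of the chain.

19 ⇒ 17 (through 18). The C7–C7a bond is cut and C7a is re-attached to the carboxyl carbon, which becomes ring carbonyl C8 of a 1H-isochromen-8-one; C7 receives a diazo group. The regiochemical problem of the five-membered ring thereby becomes the substitution pattern of an ortho-aminophenol. The forward step needs nitrogen loss coupled to migration, fast capture of the ketene, and light that nothing else in the molecule absorbs.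

17 ⇒ 16 ⇒ 15. The N–N bond of the diazo group is cut back to an amine and the amine to a nitro group. This leaves a plain nitrophenol. The forward steps need a reduction without hydrogenation and a nitrosation mild enough for the enol ether.

15 ⇒ 13 (through 14). The enol-ether bond O2–C3 is cut: C3 becomes an aldehyde carbon and O2 a benzylic hydroxyl, and this hydroxyl and the phenol are tied together as a ketal. The pyran ring is thus opened to an α-aryl aldehyde with no acidic O–H. The forward step needs acid strong enough to open the ketal and dehydrate the lactol but too weak to remove the silyl ether.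

13 ⇒ 8 + 12. The C4–C4a bond (aryl carbon to aldehyde α-carbon) is cut, dividing the molecule into a chain half and an arene half of similar size. The forward step must mono-arylate a linear aldehyde enolate in the presence of a nitro group; the silyloxy group is γ to the carbonyl, so it cannot be eliminated.

12 ⇒ 11 ⇒ 10 ⇒ 9. The two ketal C–O bonds, the benzylic C–H bond (back to formyl) and the C–N bond of the nitro group are removed in turn. This reaches a commercial bromosalicylaldehyde. The demand is nitration ortho to the hydroxyl, which becomes C7.

8 ⇒ 7 ⇒ 5 ⇒ 4. No C–C bond is cut; the aldehyde is traced through the primary alcohol to a terminal alkene and the silyl ether to the free carbinol. The forward hydroboration must select the monosubstituted alkene over two trisubstituted ones.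

4 ⇒ 1 + 2. The bond between the carbinol carbon and the allyl methylene is cut, which is the step that sets the stereocentre. The forward reaction must control the enantioface of a β,β-disubstituted enal, add 1,2 only, and leave the (E)-geometry intact.

**Other disconnections considered**

Alternative 1: The cut removes both bonds flanking the chain methylene region at once, C4–C1′ and C2′–C3′. In the forward sense the boron ate complex from vinyl boronate A3 and dienyllithium A4 would meet triflate A2 under Pd(OAc)2 and a chiral ferrocenyl diphosphine. Arylpalladium adds to the vinyl terminus while the dienyl group shifts from boron to carbon, giving allylic boronate A1 with C2′ set by the catalyst. Stereoretentive C–B oxidation and acetylation would lead to A5, and formylation to 24.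
- In its favour: ring, methylene and chain are joined in one catalytic enantioselective event, and the chain needs no separate multi-step preparation. On convergence and chain step economy it is better than the chosen plan.
- Against it here: A2 is the triflate of a hydroxy-pseudoazulene of doubtful accessibility and stability. A1 is an α-chiral allylic boronate prone to 1,3-boron shift, so oxidation would have to follow at once. The formyl group is still missing, so a late electrophilic formylation must distinguish C7 from C5 on an acid-sensitive substrate.
- Comparison: both plans set the single stereocentre by catalyst control, so they are equal on that point. The chosen plan fixes the C7 position by the migration itself, whereas this one relies on innate ring reactivity. Overall step count is probably similar once A2 and the formylation are counted.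

Alternative 2: The cut is at C4–C4a and O2–C1. Forward, aminofulvene A6 would be C-alkylated at the ring carbon next to its exocyclic carbon by α-bromoaldehyde A7, and the aldehyde enol oxygen would then displace dimethylamine to close the pyran, giving A5 directly; Vilsmeier formylation would give 24.
- In its favour: the bicycle forms in one operation at the final oxidation level, with the complete acetoxy chain in place and no redox adjustment. On step economy it is clearly better than the chosen plan.
- Against it here: A7 combines a secondary α-bromoaldehyde with an allylic acetate. The liberated dimethylamine can cleave the acetate, condense with the aldehyde or promote loss of HBr, and C-alkylation by a secondary bromide must compete with these. The acidic Vilsmeier step then has to spare the allylic acetate and choose C7 over C5; shielding of C5 by the C4 chain helps but does not guarantee this.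
- Comparison: the stereocentre would come from the same allylboration chemistry, so the plans are equal there. The chosen plan is longer but each C–C bond-forming step has a defined regiochemical outcome.

Alternative 3: The cut is at C5=C6. Forward, second-generation Grubbs catalyst would join the 4-vinyl and 3-allyl groups of pyranol A9, and 1,4-loss of the tertiary hydroxyl with a C7 hydrogen would give A8; formylation would give 22.
- In its favour: ring-closing metathesis of two monosubstituted olefins to a cyclopentene is very reliable. Aromatisation is a simple dehydration and needs no oxidant, and there is no diazo intermediate or photochemistry. On operational simplicity and scale it is better than the chosen plan.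
- Against it here: A9 is a 4H-pyran-4-ol that ionises easily to a pyrylium ion. It needs a differentially 3,5-disubstituted pyran-4-one and a 1,2-selective vinyl addition, and the formyl group again arrives late by electrophilic substitution.
- Comparison: the chosen plan locates the C7 substituent by construction, and this alternative does not. Both carry the same silyl-protected chain, so they are equal on stereocontrol, and the step counts are likely close.

Key step: step 12

Remark on the chemistry: the acetoxy carbon of the target is read as S and the adjacent olefin as E. The diazo-oxide 17 and the ester 19 were checked against the target (same 2S,3E chain on C4, carboxyl carbon on the carbon next to C7a) and needed no correction. TBS = tert-butyldimethylsilyl; TBSO = its oxy group.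

**Route**

Step 1
Reactants: 1 geranial [(2E)-3,7-dimethylocta-2,6-dienal]; 2 allylboronic acid pinacol ester
Product: 4 (4S,5E)-6,10-dimethylundeca-1,5,9-trien-4-ol, via pinacol borate 3 (not isolated)
Conditions: (S)-TRIP [(S)-3,3′-bis(2,4,6-triisopropylphenyl)-1,1′-binaphthyl-2,2′-diyl hydrogen phosphate] (5 mol%), 4 Å MS, PhMe, −30 °C; aq. NaHCO3
Reagents that add atoms: none
Why: Chiral phosphoric acid-catalysed asymmetric allylboration through a closed chair transition state, which adds 1,2 only and leaves the (E)-enal geometry intact. The (S)-acid is chosen as the enantiomer expected to expose the Si face of the formyl group, which gives the 4S carbinol; should the sense prove opposite, the antipodal acid is used, and the configuration is to be confirmed by Mosher ester analysis.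

Step 2
Reactants: 4 (4S,5E)-6,10-dimethylundeca-1,5,9-trien-4-ol
Product: 5 tert-butyl{[(4S,5E)-6,10-dimethylundeca-1,5,9-trien-4-yl]oxy}dimethylsilane
Conditions: TBSCl, imidazole, DMF, rt
Reagents that add atoms: tert-butyldimethylsilyl chloride, CC(C)(C)[Si](C)(C)Cl
Why: Standard silylation of a secondary allylic alcohol; only the O–H bond reacts, so the configuration is retained, and the silyl ether protects the carbinol through hydroboration, enolate arylation, reductions and oxidations.

Step 3
Reactants: 5 tert-butyl{[(4S,5E)-6,10-dimethylundeca-1,5,9-trien-4-yl]oxy}dimethylsilane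
Product: 7 (4S,5E)-4-(TBSO)-6,10-dimethylundeca-5,9-dien-1-ol, via alkylborane 6 (not isolated)
Conditions: 9-BBN, THF, 0 °C to rt; then NaOH, H2O2, 0 °C
Reagents that add atoms: 9-borabicyclo[3.3.1]nonane, B1C2CCCC1CCC2 (boron framework of 6 only); hydrogen peroxide, OO (hydroxyl oxygen of 7)
Why: Anti-Markovnikov hydroboration–oxidation; the bulky borane reacts with the monosubstituted terminal alkene and not with the two trisubstituted ones, and alkaline peroxide oxidises the C–B bond without touching the silyl ether or the alkenes.

Step 4
Reactants: 7 (4S,5E)-4-(TBSO)-6,10-dimethylundeca-5,9-dien-1-ol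
Product: 8 (4S,5E)-4-(TBSO)-6,10-dimethylundeca-5,9-dienal
Conditions: Dess–Martin periodinane, pyridine, CH2Cl2, 0 °C to rt
Reagents that add atoms: none
Why: Dess–Martin oxidation of a primary alcohol to the aldehyde under buffered conditions; there is no α-stereocentre to epimerise and the silyl ether and alkenes are inert.

Step 5
Reactants: 9 2-bromo-6-hydroxybenzaldehyde
Product: 10 6-bromo-2-hydroxy-3-nitrobenzaldehyde
Conditions: HNO3 (65%, 1.05 equiv), AcOH, 10–15 °C; separation from the para-nitro isomer
Reagents that add atoms: nitric acid, O[N+](=O)[O-]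
Why: Electrophilic aromatic nitration directed by the phenol; the position ortho to OH is also para to Br, whereas the competing para position is ortho to Br and more hindered, so the 3-nitro isomer should predominate and the minor isomer is removed by crystallisation or chromatography.

Step 6
Reactants: 10 6-bromo-2-hydroxy-3-nitrobenzaldehyde
Product: 11 3-bromo-2-(hydroxymethyl)-6-nitrophenol
Conditions: NaBH4, MeOH–THF, 0 °C
Reagents that add atoms: none
Why: Chemoselective borohydride reduction of the aryl aldehyde; the nitro group and the aryl bromide are inert to NaBH4 at this temperature.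

Step 7
Reactants: 11 3-bromo-2-(hydroxymethyl)-6-nitrophenol
Product: 12 5-bromo-2,2-dimethyl-8-nitro-4H-1,3-benzodioxine
Conditions: Me2C(OMe)2, TsOH·H2O (cat.), acetone, rt
Reagents that add atoms: 2,2-dimethoxypropane, COC(C)(C)OC
Why: Acid-catalysed transketalisation of the saligenin-type 1,3-diol to a six-membered isopropylidene ketal; this removes both acidic O–H groups in one step so that the enolate arylation meets a neutral aryl bromide.

Step 8
Reactants: 8 (4S,5E)-4-(TBSO)-6,10-dimethylundeca-5,9-dienal; 12 5-bromo-2,2-dimethyl-8-nitro-4H-1,3-benzodioxine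
Product: 13 (4S,5E)-4-(TBSO)-2-(2,2-dimethyl-8-nitro-4H-1,3-benzodioxin-5-yl)-6,10-dimethylundeca-5,9-dienal (mixture of C2 epimers)
Conditions: Pd(OAc)2 (5 mol%), rac-BINAP (7.5 mol%), Cs2CO3, 1,4-dioxane, 80 °C; 8 in slight excess
Reagents that add atoms: none
Why: Palladium-catalysed α-arylation of an aldehyde: oxidative addition of the aryl bromide (activated by the para nitro group) to zerovalent palladium, carbonate-mediated formation of the palladium enolate and C–C reductive elimination, with the bidentate ligand and the tertiary product centre disfavouring a second arylation. The new C2 centre forms as an epimer mixture, which does not matter because C2 becomes sp2 in step 9.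

Step 9
Reactants: 13 (4S,5E)-4-(TBSO)-2-(2,2-dimethyl-8-nitro-4H-1,3-benzodioxin-5-yl)-6,10-dimethylundeca-5,9-dienal
Product: 15 4-[(2S,3E)-2-(TBSO)-4,8-dimethylnona-3,7-dien-1-yl]-7-nitro-1H-isochromen-8-ol, via lactol 14 (not isolated)
Conditions: PPTS (0.3 equiv), THF–H2O 10:1, 40 °C; then PPTS, PhMe, 4 Å MS, 60 °C
Reagents that add atoms: none
Why: Acid-catalysed ketal hydrolysis, lactol formation and dehydration to the cyclic enol ether. The nitrophenoxide is a good leaving group, so the mixed ketal should open under pyridinium-acid catalysis that leaves the secondary silyl ether alone, and loss of water from 14 is driven by conjugation of the new C3=C4 bond with the arene.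

Step 10
Reactants: 15 4-[(2S,3E)-2-(TBSO)-4,8-dimethylnona-3,7-dien-1-yl]-7-nitro-1H-isochromen-8-ol
Product: 16 7-amino-4-[(2S,3E)-2-(TBSO)-4,8-dimethylnona-3,7-dien-1-yl]-1H-isochromen-8-ol
Conditions: Na2S2O4, NaHCO3, THF–H2O, rt, argon; used crude
Reagents that add atoms: none
Why: Dithionite (electron-transfer) reduction of a nitroarene to the aniline under buffered conditions; no hydrogenation catalyst is involved, so the enol ether and the chain alkenes are untouched.

Step 11
Reactants: 16 7-amino-4-[(2S,3E)-2-(TBSO)-4,8-dimethylnona-3,7-dien-1-yl]-1H-isochromen-8-ol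
Product: 17 7-diazo-4-[(2S,3E)-2-(TBSO)-4,8-dimethylnona-3,7-dien-1-yl]-1H-isochromen-8(7H)-one
Conditions: t-BuONO (1.2 equiv), AcOH (1.0 equiv), THF, 0 °C, dark
Reagents that add atoms: tert-butyl nitrite, CC(C)(C)ON=O
Why: Aprotic diazotisation of an ortho-aminophenol with an alkyl nitrite: N-nitrosation, tautomerisation and loss of water give the diazonium ion, which the neighbouring phenol neutralises to the diazo-oxide (ortho-quinone diazide). Only one equivalent of a weak acid is present, which should spare the enol ether and the allylic silyl ether.

Step 12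
Reactants: 17 7-diazo-4-[(2S,3E)-2-(TBSO)-4,8-dimethylnona-3,7-dien-1-yl]-1H-isochromen-8(7H)-one
Product: 19 methyl 4-[(2S,3E)-2-(TBSO)-4,8-dimethylnona-3,7-dien-1-yl]-1,7-dihydrocyclopenta[c]pyran-7-carboxylate (C7 epimers and double-bond tautomers), via ketene 18 (not isolated)
Conditions: hν (395 nm LED), MeOH–THF 4:1, 0.01 M, argon, 10 °C; concentrated cold and used at once
Reagents that add atoms: methanol, CO
Why: Excitation of the diazo-oxide near 400 nm expels N2 and, because diazo and carbonyl groups are held s-cis in the ring, the fusion carbon C8a should shift from carbonyl carbon C8 to C7 in concert with nitrogen loss, leaving a free carbene little chance to insert or abstract hydrogen. The shift makes the C7–C7a bond (cyclopenta[c]pyran numbering) and turns C8 into the exocyclic ketene carbon of 18, which methanol captures to give 19 after tautomerisation of the enol. The closest known reaction type is the photochemical Wolff rearrangement of ortho-quinone diazides, which contracts the benzenoid ring to a cyclopentadiene- or indene-carboxylic acid derivative. The five-membered ring is thus closed by a 1,2-shift with ring contraction and not by a cyclisation, so no ring-size or endo/exo question arises. No stereocentre of the target is created: C7 of 19 forms as an epimer and tautomer mixture that step 13 erases, and the remote C2′ centre is not involved. Regiochemistry needs no control, because C8a is the only carbon on the carbonyl that can migrate, which puts the carboxyl carbon on the ring carbon next to C7a. Chemoselectivity rests on the wavelength, at which only the diazo-oxide absorbs while the enol ether, silyl ether and isolated alkenes are transparent, and on high dilution and full conversion, which limit azo coupling between unreacted 17 and the nucleophilic diene 19.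

Step 13
Reactants: 19 methyl 4-[(2S,3E)-2-(TBSO)-4,8-dimethylnona-3,7-dien-1-yl]-1,7-dihydrocyclopenta[c]pyran-7-carboxylate
Product: 20 methyl 4-[(2S,3E)-2-(TBSO)-4,8-dimethylnona-3,7-dien-1-yl]cyclopenta[c]pyran-7-carboxylate
Conditions: DDQ (1.05 equiv), CH2Cl2, 0 °C
Reagents that add atoms: none
Why: Dehydrogenative aromatisation with DDQ: hydride abstraction from C1 (α to oxygen and conjugated with the diene) gives a stabilised oxocarbenium ion and loss of the acidic C7 proton completes the 10π system, so all tautomers of 19 converge on 20. The gain in aromatic stabilisation should make the core far more reactive toward the quinone than the silyl ether or the isolated alkenes.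

Step 14
Reactants: 20 methyl 4-[(2S,3E)-2-(TBSO)-4,8-dimethylnona-3,7-dien-1-yl]cyclopenta[c]pyran-7-carboxylate
Product: 21 {4-[(2S,3E)-2-(TBSO)-4,8-dimethylnona-3,7-dien-1-yl]cyclopenta[c]pyran-7-yl}methanol
Conditions: i-Bu2AlH (2.5 equiv), CH2Cl2, −78 °C; aq. KNaC4H4O6; used at once
Reagents that add atoms: none
Why: Hydride reduction of an ester to the primary alcohol with i-Bu2AlH; the silyl ether, the enol-ether core and the alkenes are inert, and the basic tartrate work-up avoids the acid to which the electron-rich heteroarylmethanol is sensitive.

Step 15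
Reactants: 21 {4-[(2S,3E)-2-(TBSO)-4,8-dimethylnona-3,7-dien-1-yl]cyclopenta[c]pyran-7-yl}methanol
Product: 22 4-[(2S,3E)-2-(TBSO)-4,8-dimethylnona-3,7-dien-1-yl]cyclopenta[c]pyran-7-carbaldehyde
Conditions: activated MnO2 (excess), CH2Cl2, rt
Reagents that add atoms: none
Why: MnO2 oxidation of an activated (heteroaryl, allylic-type) primary alcohol; the neutral heterogeneous oxidant stops at the aldehyde and does not touch the isolated alkenes or the silyl ether.

Step 16
Reactants: 22 4-[(2S,3E)-2-(TBSO)-4,8-dimethylnona-3,7-dien-1-yl]cyclopenta[c]pyran-7-carbaldehyde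
Product: 23 4-[(2S,3E)-2-hydroxy-4,8-dimethylnona-3,7-dien-1-yl]cyclopenta[c]pyran-7-carbaldehyde
Conditions: Bu4NF, AcOH (1:1), THF, 0 °C to rt
Reagents that add atoms: none
Why: Fluoride-mediated desilylation driven by Si–F bond formation; acetic acid buffers the alkoxide so that the aldehyde and the core are not exposed to strong base, and the C–O bond at the stereocentre is not broken, so the configuration is retained.

Step 17
Reactants: 23 4-[(2S,3E)-2-hydroxy-4,8-dimethylnona-3,7-dien-1-yl]cyclopenta[c]pyran-7-carbaldehyde
Product: 24 (2S,3E)-1-(7-formylcyclopenta[c]pyran-4-yl)-4,8-dimethylnona-3,7-dien-2-yl acetate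
Conditions: Ac2O, pyridine, DMAP (cat.), CH2Cl2, 0 °C
Reagents that add atoms: acetic anhydride, CC(=O)OC(C)=O
Why: DMAP-catalysed acylation of a secondary allylic alcohol under basic conditions that avoid ionisation of the allylic C–O bond; only the O–H bond reacts, so C2′ keeps its S configuration.

**Compound list**

1 | geranial, (2E)-3,7-dimethylocta-2,6-dienal | CC(C)=CCC/C(C)=C/C=O | starting material
2 | allylboronic acid pinacol ester | C=CCB1OC(C)(C)C(C)(C)O1 | starting material
3 | 2-{[(4S,5E)-6,10-dimethylundeca-1,5,9-trien-4-yl]oxy}-4,4,5,5-tetramethyl-1,3,2-dioxaborolane | C=CC[C@H](OB1OC(C)(C)C(C)(C)O1)/C=C(\C)CCC=C(C)C | intermediate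
4 | (4S,5E)-6,10-dimethylundeca-1,5,9-trien-4-ol | C=CC[C@H](O)/C=C(\C)CCC=C(C)C | intermediate
5 | tert-butyl{[(4S,5E)-6,10-dimethylundeca-1,5,9-trien-4-yl]oxy}dimethylsilane | C=CC[C@H](O[Si](C)(C)C(C)(C)C)/C=C(\C)CCC=C(C)C | intermediate
6 | 9-[(4S,5E)-4-(TBSO)-6,10-dimethylundeca-5,9-dien-1-yl]-9-borabicyclo[3.3.1]nonane | B1(CCC[C@H](O[Si](C)(C)C(C)(C)C)/C=C(\C)CCC=C(C)C)C2CCCC1CCC2 | intermediate
7 | (4S,5E)-4-(TBSO)-6,10-dimethylundeca-5,9-dien-1-ol | OCCC[C@H](O[Si](C)(C)C(C)(C)C)/C=C(\C)CCC=C(C)C | intermediate
8 | (4S,5E)-4-(TBSO)-6,10-dimethylundeca-5,9-dienal | O=CCC[C@H](O[Si](C)(C)C(C)(C)C)/C=C(\C)CCC=C(C)C | intermediate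
9 | 2-bromo-6-hydroxybenzaldehyde | O=Cc1c(O)cccc1Br | starting material
10 | 6-bromo-2-hydroxy-3-nitrobenzaldehyde | O=Cc1c(O)c([N+](=O)[O-])ccc1Br | intermediate
11 | 3-bromo-2-(hydroxymethyl)-6-nitrophenol | OCc1c(O)c([N+](=O)[O-])ccc1Br | intermediate
12 | 5-bromo-2,2-dimethyl-8-nitro-4H-1,3-benzodioxine | CC1(C)OCc2c(Br)ccc([N+](=O)[O-])c2O1 | intermediate
13 | (4S,5E)-4-(TBSO)-2-(2,2-dimethyl-8-nitro-4H-1,3-benzodioxin-5-yl)-6,10-dimethylundeca-5,9-dienal (C2 epimers) | O=CC(C[C@H](O[Si](C)(C)C(C)(C)C)/C=C(\C)CCC=C(C)C)c1ccc([N+](=O)[O-])c2OC(C)(C)OCc12 | intermediate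
14 | 4-[(2S,3E)-2-(TBSO)-4,8-dimethylnona-3,7-dien-1-yl]-7-nitro-3,4-dihydro-1H-isochromene-3,8-diol (C3/C4 diastereomers) | OC1OCc2c(O)c([N+](=O)[O-])ccc2C1C[C@H](O[Si](C)(C)C(C)(C)C)/C=C(\C)CCC=C(C)C | intermediate
15 | 4-[(2S,3E)-2-(TBSO)-4,8-dimethylnona-3,7-dien-1-yl]-7-nitro-1H-isochromen-8-ol | Oc1c([N+](=O)[O-])ccc2c1COC=C2C[C@H](O[Si](C)(C)C(C)(C)C)/C=C(\C)CCC=C(C)C | intermediate
16 | 7-amino-4-[(2S,3E)-2-(TBSO)-4,8-dimethylnona-3,7-dien-1-yl]-1H-isochromen-8-ol | Nc1ccc2c(c1O)COC=C2C[C@H](O[Si](C)(C)C(C)(C)C)/C=C(\C)CCC=C(C)C | intermediate
17 | 7-diazo-4-[(2S,3E)-2-(TBSO)-4,8-dimethylnona-3,7-dien-1-yl]-1H-isochromen-8(7H)-one | [N-]=[N+]=C1C=CC2=C(COC=C2C[C@H](O[Si](C)(C)C(C)(C)C)/C=C(\C)CCC=C(C)C)C1=O | intermediate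
18 | 7-(oxomethylidene)-4-[(2S,3E)-2-(TBSO)-4,8-dimethylnona-3,7-dien-1-yl]-1,7-dihydrocyclopenta[c]pyran (ketene) | O=C=C1C=CC2=C1COC=C2C[C@H](O[Si](C)(C)C(C)(C)C)/C=C(\C)CCC=C(C)C | intermediate
19 | methyl 4-[(2S,3E)-2-(TBSO)-4,8-dimethylnona-3,7-dien-1-yl]-1,7-dihydrocyclopenta[c]pyran-7-carboxylate | COC(=O)C1C=CC2=C1COC=C2C[C@H](O[Si](C)(C)C(C)(C)C)/C=C(\C)CCC=C(C)C | intermediate
20 | methyl 4-[(2S,3E)-2-(TBSO)-4,8-dimethylnona-3,7-dien-1-yl]cyclopenta[c]pyran-7-carboxylate | COC(=O)c1ccc2c(C[C@H](O[Si](C)(C)C(C)(C)C)/C=C(\C)CCC=C(C)C)cocc1-2 | intermediate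
21 | {4-[(2S,3E)-2-(TBSO)-4,8-dimethylnona-3,7-dien-1-yl]cyclopenta[c]pyran-7-yl}methanol | OCc1ccc2c(C[C@H](O[Si](C)(C)C(C)(C)C)/C=C(\C)CCC=C(C)C)cocc1-2 | intermediate
22 | 4-[(2S,3E)-2-(TBSO)-4,8-dimethylnona-3,7-dien-1-yl]cyclopenta[c]pyran-7-carbaldehyde | O=Cc1ccc2c(C[C@H](O[Si](C)(C)C(C)(C)C)/C=C(\C)CCC=C(C)C)cocc1-2 | intermediate
23 | 4-[(2S,3E)-2-hydroxy-4,8-dimethylnona-3,7-dien-1-yl]cyclopenta[c]pyran-7-carbaldehyde | O=Cc1ccc2c(C[C@H](O)/C=C(\C)CCC=C(C)C)cocc1-2 | intermediate
24 | (2S,3E)-1-(7-formylcyclopenta[c]pyran-4-yl)-4,8-dimethylnona-3,7-dien-2-yl acetate | CC(=O)O[C@H](/C=C(\C)CCC=C(C)C)Cc1cocc2c(C=O)ccc1-2 | target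

**Step count and least certain steps**

Total: 17 steps. Longest linear sequence: 14 steps (steps 1–4 and 8–17, from geranial); the arene branch (steps 5–7) joins at step 8.

Step 12 (key step). The most likely failure is loss of material after the rearrangement, not the rearrangement itself. The nucleophilic cyclopentadiene ester is generated in the presence of unconsumed electrophilic diazo-oxide (azo coupling), it can dimerise by Diels–Alder reaction before it is oxidised, and a carbene that escapes migration can insert into the O–H bond of the solvent. The fallback changes the ketene trap and the intermediate that is carried. It sets out from 17, which would be irradiated in THF–water buffered with NaHCO3 so that ketene 18 is captured by water. The product is then held as a carboxylate that can be extracted away from neutral by-products and gives, after careful acidification, the dihydro acid F1. DDQ would convert it to the aromatic cyclopenta[c]pyran-7-carboxylic acid F2, and O-methylation (MeI, K2CO3, DMF) would return to the route at 20.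

Step 8. Base-mediated self-aldol condensation of the linear aldehyde can outrun the arylation, and reductive elimination at the ortho-substituted aryl palladium may be slow. The fallback moves the arylation to the ester oxidation level, where enolate coupling is more tolerant. It sets out from 8, which would be oxidised (NaClO2, NaH2PO4, 2-methylbut-2-ene) to the acid F3 and methylated to the methyl ester F4. Its zinc enolate (LiN(i-Pr)2, then ZnCl2) would be coupled with 12 using Pd(dba)2 (bis(dibenzylideneacetone)palladium) and P(t-Bu)3 to give the α-aryl ester F5. Reduction with i-Bu2AlH at −78 °C would return to the route at 13.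

Step 11. The nitrosating agent can attack the electron-rich enol ether, adventitious acid can hydrate it, and the aminophenol can oxidise in air before it is diazotised. The fallback changes the order of events so that no enol ether is present during nitrosation. It sets out from 13, with the hydrolysis of step 9 stopped at lactol 14. Dithionite reduction would give the aminophenol lactol F6 and diazotisation (t-BuONO, AcOH) the diazo-oxide lactol F7. Dehydration (PPTS, PhMe, 4 Å MS, 60 °C, dark) would return to the route at 17.

Step 13. DDQ is also a dienophile and can add to the cyclopentadiene instead of abstracting hydride, and excess oxidant can attack the allylic positions of the chain. The fallback replaces hydride abstraction by halogenation and elimination. It sets out from 19, which would be deprotonated at C7 (LiN(SiMe3)2, THF, −78 °C) and brominated with N-bromosuccinimide to the 7-bromo ester F8. DBU would then remove HBr by 1,6-elimination (hydrogen from C1, bromide from C7) and return to the route at 20.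

Step 14. The heteroarylmethanol 21 carries its hydroxyl on a carbon attached to the electron-rich five-membered ring and can ionise and oligomerise during work-up or storage. The fallback avoids the alcohol altogether. It sets out from 20, which would be converted with MeNH(OMe)·HCl and i-PrMgCl into the N-methoxy-N-methylamide F9. Reduction with i-Bu2AlH at −78 °C, through the stable chelated adduct, would return to the route at 22, so that step 15 is not needed.

**Further compounds**

F1 | step 12 | 4-[(2S,3E)-2-(TBSO)-4,8-dimethylnona-3,7-dien-1-yl]-1,7-dihydrocyclopenta[c]pyran-7-carboxylic acid | OC(=O)C1C=CC2=C1COC=C2C[C@H](O[Si](C)(C)C(C)(C)C)/C=C(\C)CCC=C(C)C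
F2 | step 12 | 4-[(2S,3E)-2-(TBSO)-4,8-dimethylnona-3,7-dien-1-yl]cyclopenta[c]pyran-7-carboxylic acid | OC(=O)c1ccc2c(C[C@H](O[Si](C)(C)C(C)(C)C)/C=C(\C)CCC=C(C)C)cocc1-2
F3 | step 8 | (4S,5E)-4-(TBSO)-6,10-dimethylundeca-5,9-dienoic acid | OC(=O)CC[C@H](O[Si](C)(C)C(C)(C)C)/C=C(\C)CCC=C(C)C
F4 | step 8 | methyl (4S,5E)-4-(TBSO)-6,10-dimethylundeca-5,9-dienoate | COC(=O)CC[C@H](O[Si](C)(C)C(C)(C)C)/C=C(\C)CCC=C(C)C
F5 | step 8 | methyl (4S,5E)-4-(TBSO)-2-(2,2-dimethyl-8-nitro-4H-1,3-benzodioxin-5-yl)-6,10-dimethylundeca-5,9-dienoate (C2 epimers) | COC(=O)C(C[C@H](O[Si](C)(C)C(C)(C)C)/C=C(\C)CCC=C(C)C)c1ccc([N+](=O)[O-])c2OC(C)(C)OCc12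
F6 | step 11 | 7-amino-4-[(2S,3E)-2-(TBSO)-4,8-dimethylnona-3,7-dien-1-yl]-3,4-dihydro-1H-isochromene-3,8-diol | Nc1ccc2c(c1O)COC(O)C2C[C@H](O[Si](C)(C)C(C)(C)C)/C=C(\C)CCC=C(C)C
F7 | step 11 | 7-diazo-3-hydroxy-4-[(2S,3E)-2-(TBSO)-4,8-dimethylnona-3,7-dien-1-yl]-3,4-dihydro-1H-isochromen-8(7H)-one | [N-]=[N+]=C1C=CC2=C(COC(O)C2C[C@H](O[Si](C)(C)C(C)(C)C)/C=C(\C)CCC=C(C)C)C1=O
F8 | step 13 | methyl 7-bromo-4-[(2S,3E)-2-(TBSO)-4,8-dimethylnona-3,7-dien-1-yl]-1,7-dihydrocyclopenta[c]pyran-7-carboxylate | COC(=O)C1(Br)C=CC2=C1COC=C2C[C@H](O[Si](C)(C)C(C)(C)C)/C=C(\C)CCC=C(C)C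
F9 | step 14 | N-methoxy-N-methyl-4-[(2S,3E)-2-(TBSO)-4,8-dimethylnona-3,7-dien-1-yl]cyclopenta[c]pyran-7-carboxamide | CON(C)C(=O)c1ccc2c(C[C@H](O[Si](C)(C)C(C)(C)C)/C=C(\C)CCC=C(C)C)cocc1-2
A1 | alternative 1 | 2-[(2S,3E)-1-(cyclopenta[c]pyran-4-yl)-4,8-dimethylnona-3,7-dien-2-yl]-4,4,5,5-tetramethyl-1,3,2-dioxaborolane | CC1(C)OB(OC1(C)C)[C@H](/C=C(\C)CCC=C(C)C)Cc1cocc2cccc1-2
A2 | alternative 1 | cyclopenta[c]pyran-4-yl trifluoromethanesulfonate | O=S(=O)(Oc1cocc2cccc1-2)C(F)(F)F
A3 | alternative 1 | 2-ethenyl-4,4,5,5-tetramethyl-1,3,2-dioxaborolane | C=CB1OC(C)(C)C(C)(C)O1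
A4 | alternative 1 | [(1E)-2,6-dimethylhepta-1,5-dien-1-yl]lithium | [Li]/C=C(\C)CCC=C(C)C
A5 | alternative 2 | (2S,3E)-1-(cyclopenta[c]pyran-4-yl)-4,8-dimethylnona-3,7-dien-2-yl acetate | CC(=O)O[C@H](/C=C(\C)CCC=C(C)C)Cc1cocc2cccc1-2
A6 | alternative 2 | 6-(dimethylamino)fulvene | CN(C)C=C1C=CC=C1
A7 | alternative 2 | (4S,5E)-2-bromo-6,10-dimethyl-1-oxoundeca-5,9-dien-4-yl acetate (C2 epimers) | O=CC(Br)C[C@H](OC(C)=O)/C=C(\C)CCC=C(C)C
A8 | alternative 3 | tert-butyl{[(2S,3E)-1-(cyclopenta[c]pyran-4-yl)-4,8-dimethylnona-3,7-dien-2-yl]oxy}dimethylsilane | CC(C)(C)[Si](C)(C)O[C@H](/C=C(\C)CCC=C(C)C)Cc1cocc2cccc1-2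
A9 | alternative 3 | 4-ethenyl-3-(prop-2-en-1-yl)-5-[(2S,3E)-2-(TBSO)-4,8-dimethylnona-3,7-dien-1-yl]-4H-pyran-4-ol | C=CCC1=COC=C(C[C@H](O[Si](C)(C)C(C)(C)C)/C=C(\C)CCC=C(C)C)C1(O)C=C
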